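**Retrosynthetic overview**
- The target comes from a protected 3-hydroxyisoflavanone (a tertiary ketol) by acid: MOM removal and loss of water across C2–C3.
- The ketol comes from a 2-(2-aryl-2-oxoethoxy)benzaldehyde by forming the C4–C3 bond: the aldehyde carbon, turned into an acyl anion equivalent by an N-heterocyclic carbene, attacks the ketone carbon (intramolecular crossed benzoin).
- The keto-aldehyde comes from O-alkylation of a ring A salicylaldehyde with a ring B phenacyl bromide.
- The ring A piece comes from 2,4,6-trihydroxybenzaldehyde (bis-MOM, O-prenylation, para-Claisen–Cope); the ring B piece from 2,4-dihydroxyacetophenone (C-prenylation, MOM/methyl, α-bromination).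
- Rings A and B are bought as aromatics; ring C (the pyranone) is the only ring formed, closed in the benzoin step and aromatised in the last step.

Assumption: the target has no stereocentre and no stereogenic double bond, so it is achiral and needs no stereocontrol; the one stereocentre made on the way (C3 of 15 and 16) is racemic and is erased in step 9. Prenyl = 3-methylbut-2-en-1-yl; MOM = methoxymethyl.

**Route**

Step 1
Reactants: 1 2,4,6-trihydroxybenzaldehyde
Product: 2 2-hydroxy-4,6-bis(methoxymethoxy)benzaldehyde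
Conditions: MOMCl (2.1 equiv), i-Pr2NEt, CH2Cl2, 0 °C to rt
Reagents that add atoms: chloromethyl methyl ether (MOMCl), COCCl
Why: Williamson-type O-alkylation (MOM protection) in which the two free hydroxyls react while the hydroxyl hydrogen-bonded to the formyl group, the least nucleophilic one, stays free.

Step 2
Reactants: 2 2-hydroxy-4,6-bis(methoxymethoxy)benzaldehyde; 3 prenyl bromide (1-bromo-3-methylbut-2-ene)
Product: 4 2,4-bis(methoxymethoxy)-6-[(3-methylbut-2-en-1-yl)oxy]benzaldehyde
Conditions: K2CO3, DMF, rt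
Reagents that add atoms: none
Why: Williamson ether synthesis, the remaining phenoxide displacing bromide at the primary allylic carbon (SN2).

Step 3
Reactants: 4 2,4-bis(methoxymethoxy)-6-[(3-methylbut-2-en-1-yl)oxy]benzaldehyde
Product: 7 6-hydroxy-2,4-bis(methoxymethoxy)-3-(3-methylbut-2-en-1-yl)benzaldehyde, via ortho-dienone 5 (not isolated), via para-dienone 6 (not isolated)
Conditions: PhNEt2, 200 °C, sealed tube
Reagents that add atoms: none
Why: tandem aromatic Claisen/Cope rearrangement (para-Claisen): the [3,3] shift to the free ortho carbon gives 5, whose 1,1-dimethylallyl group undergoes a Cope [3,3] shift to the para carbon faster than 5 enolises, and 6 tautomerises, so the normal prenyl group lands between the two MOM ethers and the hydroxyl ortho to the aldehyde is set free.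

Step 4
Reactants: 8 2,4-dihydroxyacetophenone; 3 prenyl bromide (1-bromo-3-methylbut-2-ene)
Product: 9 1-[2,4-dihydroxy-3-(3-methylbut-2-en-1-yl)phenyl]ethanone
Conditions: 10% aq. KOH, 0 °C to rt
Reagents that add atoms: none
Why: phenoxide C-alkylation (nuclear prenylation) in water, where the dianion reacts at C3, the carbon activated by both oxygens; the yield is modest (about 25–35%) and the 5-prenyl and O-prenyl by-products are removed by chromatography.

Step 5
Reactants: 9 1-[2,4-dihydroxy-3-(3-methylbut-2-en-1-yl)phenyl]ethanone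
Product: 11 1-[2-methoxy-4-(methoxymethoxy)-3-(3-methylbut-2-en-1-yl)phenyl]ethanone, via 4-O-MOM phenol 10 (not isolated)
Conditions: MOMCl (1.05 equiv), K2CO3, acetone, 0 °C to rt; then Me2SO4, reflux
Reagents that add atoms: chloromethyl methyl ether (MOMCl), COCCl; dimethyl sulfate, COS(=O)(=O)OC
Why: two Williamson O-alkylations in one pot, the free 4-hydroxyl reacting with MOMCl at room temperature while the chelated and flanked 2-hydroxyl only reacts with dimethyl sulfate at reflux.

Step 6
Reactants: 11 1-[2-methoxy-4-(methoxymethoxy)-3-(3-methylbut-2-en-1-yl)phenyl]ethanone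
Product: 13 2-bromo-1-[2-methoxy-4-(methoxymethoxy)-3-(3-methylbut-2-en-1-yl)phenyl]ethanone, via trimethylsilyl enol ether 12 (not isolated)
Conditions: LiN(SiMe3)2, THF, −78 °C; Me3SiCl, −78 to 0 °C; then NBS (1.0 equiv), THF, −78 °C
Reagents that add atoms: N-bromosuccinimide, O=C1CCC(=O)N1Br; chlorotrimethylsilane, C[Si](C)(C)Cl (silyl group of 12 only)
Why: α-bromination of a ketone through its silyl enol ether, the methyl ketone having a single enolisable site and the electron-rich enol ether reacting with NBS at −78 °C far faster than the prenyl alkene or the arene.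

Step 7
Reactants: 7 6-hydroxy-2,4-bis(methoxymethoxy)-3-(3-methylbut-2-en-1-yl)benzaldehyde; 13 2-bromo-1-[2-methoxy-4-(methoxymethoxy)-3-(3-methylbut-2-en-1-yl)phenyl]ethanone
Product: 14 6-{2-[2-methoxy-4-(methoxymethoxy)-3-(3-methylbut-2-en-1-yl)phenyl]-2-oxoethoxy}-2,4-bis(methoxymethoxy)-3-(3-methylbut-2-en-1-yl)benzaldehyde
Conditions: K2CO3, acetone, rt
Reagents that add atoms: none
Why: Williamson ether synthesis (SN2 of the phenoxide on a phenacyl bromide), run with a mild base at room temperature so that the product does not go on to the Rap–Stoermer aldol cyclisation.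

Step 8
Reactants: 14 6-{2-[2-methoxy-4-(methoxymethoxy)-3-(3-methylbut-2-en-1-yl)phenyl]-2-oxoethoxy}-2,4-bis(methoxymethoxy)-3-(3-methylbut-2-en-1-yl)benzaldehyde
Product: 15 rac-3-hydroxy-3-[2-methoxy-4-(methoxymethoxy)-3-(3-methylbut-2-en-1-yl)phenyl]-5,7-bis(methoxymethoxy)-6-(3-methylbut-2-en-1-yl)-2,3-dihydro-4H-chromen-4-one
Conditions: 2-(pentafluorophenyl)-6,7-dihydro-5H-pyrrolo[2,1-c][1,2,4]triazol-2-ium tetrafluoroborate (20 mol %), 1,8-diazabicyclo[5.4.0]undec-7-ene (15 mol %), THF, rt to 40 °C, argon
Reagents that add atoms: none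
Why: N-heterocyclic carbene catalysed intramolecular crossed aldehyde–ketone benzoin reaction, in which the carbene converts the aldehyde carbon into a Breslow intermediate (acyl anion equivalent) that adds to the tethered ketone carbon in a six-membered closure, a known route to 3-hydroxychroman-4-ones from ortho-alkoxy benzaldehydes, though this hindered, electron-rich aldehyde is a demanding case; keeping the base below the precatalyst loading limits the competing aldol, and the new C3 stereocentre forms racemic and is erased in step 9.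

Step 9
Reactants: 15 rac-3-hydroxy-3-[2-methoxy-4-(methoxymethoxy)-3-(3-methylbut-2-en-1-yl)phenyl]-5,7-bis(methoxymethoxy)-6-(3-methylbut-2-en-1-yl)-2,3-dihydro-4H-chromen-4-one
Product: 17 2'-methoxylupalbigenin (5,7-dihydroxy-3-[4-hydroxy-2-methoxy-3-(3-methylbut-2-en-1-yl)phenyl]-6-(3-methylbut-2-en-1-yl)-4H-chromen-4-one), via MOM-free ketol 16 (not isolated)
Conditions: 3 M aq. HCl, MeOH, 50 °C, 1–2 h
Reagents that add atoms: none
Why: acid-catalysed acetal cleavage (MOM removal) followed by E1 dehydration, the tertiary benzylic hydroxyl ionising through a para-quinone-methide-type cation once the 4'-hydroxyl is free and loss of a C2 proton giving the aromatic 4-pyranone; the time is kept short to avoid chroman formation from the prenyl groups, and no stereocentre remains.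

**Compound list**
1 | 2,4,6-trihydroxybenzaldehyde | O=Cc1c(O)cc(O)cc1O | starting material
2 | 2-hydroxy-4,6-bis(methoxymethoxy)benzaldehyde | O=Cc1c(O)cc(OCOC)cc1OCOC | intermediate
3 | prenyl bromide (1-bromo-3-methylbut-2-ene) | CC(C)=CCBr | starting material
4 | 2,4-bis(methoxymethoxy)-6-[(3-methylbut-2-en-1-yl)oxy]benzaldehyde | O=Cc1c(OCC=C(C)C)cc(OCOC)cc1OCOC | intermediate
5 | ortho-dienone: 2,4-bis(methoxymethoxy)-5-(2-methylbut-3-en-2-yl)-6-oxocyclohexa-1,3-diene-1-carbaldehyde (racemic) | O=CC1=C(OCOC)C=C(OCOC)C(C(C)(C)C=C)C1=O | intermediate (not isolated)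
6 | para-dienone: 2,4-bis(methoxymethoxy)-3-(3-methylbut-2-en-1-yl)-6-oxocyclohexa-1,4-diene-1-carbaldehyde | O=CC1=C(OCOC)C(CC=C(C)C)C(OCOC)=CC1=O | intermediate (not isolated)
7 | 6-hydroxy-2,4-bis(methoxymethoxy)-3-(3-methylbut-2-en-1-yl)benzaldehyde | O=Cc1c(O)cc(OCOC)c(CC=C(C)C)c1OCOC | intermediate
8 | 2,4-dihydroxyacetophenone | CC(=O)c1ccc(O)cc1O | starting material
9 | 1-[2,4-dihydroxy-3-(3-methylbut-2-en-1-yl)phenyl]ethanone | CC(=O)c1ccc(O)c(CC=C(C)C)c1O | intermediate
10 | 1-[2-hydroxy-4-(methoxymethoxy)-3-(3-methylbut-2-en-1-yl)phenyl]ethanone | CC(=O)c1ccc(OCOC)c(CC=C(C)C)c1O | intermediate (not isolated)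
11 | 1-[2-methoxy-4-(methoxymethoxy)-3-(3-methylbut-2-en-1-yl)phenyl]ethanone | CC(=O)c1ccc(OCOC)c(CC=C(C)C)c1OC | intermediate
12 | ({1-[2-methoxy-4-(methoxymethoxy)-3-(3-methylbut-2-en-1-yl)phenyl]ethenyl}oxy)trimethylsilane | C=C(O[Si](C)(C)C)c1ccc(OCOC)c(CC=C(C)C)c1OC | intermediate (not isolated)
13 | 2-bromo-1-[2-methoxy-4-(methoxymethoxy)-3-(3-methylbut-2-en-1-yl)phenyl]ethanone | BrCC(=O)c1ccc(OCOC)c(CC=C(C)C)c1OC | intermediate
14 | 6-{2-[2-methoxy-4-(methoxymethoxy)-3-(3-methylbut-2-en-1-yl)phenyl]-2-oxoethoxy}-2,4-bis(methoxymethoxy)-3-(3-methylbut-2-en-1-yl)benzaldehyde | O=Cc1c(OCC(=O)c2ccc(OCOC)c(CC=C(C)C)c2OC)cc(OCOC)c(CC=C(C)C)c1OCOC | intermediate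
15 | rac-3-hydroxy-3-[2-methoxy-4-(methoxymethoxy)-3-(3-methylbut-2-en-1-yl)phenyl]-5,7-bis(methoxymethoxy)-6-(3-methylbut-2-en-1-yl)-2,3-dihydro-4H-chromen-4-one (racemic at C3) | O=C1c2c(OCOC)c(CC=C(C)C)c(OCOC)cc2OCC1(O)c1ccc(OCOC)c(CC=C(C)C)c1OC | intermediate
16 | rac-3,5,7-trihydroxy-3-[4-hydroxy-2-methoxy-3-(3-methylbut-2-en-1-yl)phenyl]-6-(3-methylbut-2-en-1-yl)-2,3-dihydro-4H-chromen-4-one (racemic at C3) | O=C1c2c(O)c(CC=C(C)C)c(O)cc2OCC1(O)c1ccc(O)c(CC=C(C)C)c1OC | intermediate (not isolated)
17 | 2'-methoxylupalbigenin (achiral) | COc1c(-c2coc3cc(O)c(CC=C(C)C)c(O)c3c2=O)ccc(O)c1CC=C(C)C | target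

**Step count and risks**
Total steps: 9 (steps 1–3 to the ring A piece 7, steps 4–6 to the ring B piece 13, steps 7–9 after the two are joined).
Longest linear sequence: 6 steps (1 → 2 → 4 → 7 → 14 → 15 → 17, or 8 → 9 → 11 → 13 → 14 → 15 → 17).

Three steps most likely to fail:

Step 8 (carbene-catalysed crossed benzoin). The aldehyde is electron-rich and flanked by two ortho oxygens, so the Breslow intermediate may form slowly, and base can divert 14 to a 2-aroylbenzofuran by aldol condensation. The fallback sets out from 14 and keeps the same C4–C3 bond but makes it by reductive coupling. SmI2 with t-BuOH in THF at −78 °C gives an intramolecular pinacol coupling (ketyl as the nucleophilic carbonyl carbon) to 3-[2-methoxy-4-(methoxymethoxy)-3-(3-methylbut-2-en-1-yl)phenyl]-5,7-bis(methoxymethoxy)-6-(3-methylbut-2-en-1-yl)chromane-3,4-diol F1 (racemic, cis-diol expected, either diastereomer serves). Its secondary benzylic alcohol at C4 is then oxidised with Dess–Martin periodinane in CH2Cl2 (or MnO2), the tertiary alcohol being inert, and the route is rejoined at 15. The known weakness is reductive loss of the aryloxide next to the ketone, which the fast six-membered ketyl addition has to outrun.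

Step 9 (one-pot MOM removal and dehydration). Prolonged acid can cyclise a prenyl group onto a neighbouring phenol, and dehydration may lag behind deprotection. The fallback sets out from 15 and separates the two events without Brønsted acid. Methyl N-(triethylammoniosulfonyl)carbamate (Burgess reagent) in THF at 50 °C gives syn-elimination to 3-[2-methoxy-4-(methoxymethoxy)-3-(3-methylbut-2-en-1-yl)phenyl]-5,7-bis(methoxymethoxy)-6-(3-methylbut-2-en-1-yl)-4H-chromen-4-one F2. The three MOM ethers are then removed with ZnBr2 and n-PrSH in CH2Cl2 at 0 °C within minutes, and the route is rejoined at the target 17.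

Step 4 (direct C-prenylation). Low yield and 3- versus 5-regioisomers are expected. The fallback sets out from 8 and replaces phenoxide alkylation by halogenation and cross-coupling. Iodination with I2 and HIO3 in aqueous EtOH goes between the two hydroxyls and gives 1-(2,4-dihydroxy-3-iodophenyl)ethanone F3. The one-pot protection of step 5 (MOMCl, K2CO3, acetone; then Me2SO4, reflux) passes through 1-[2-hydroxy-3-iodo-4-(methoxymethoxy)phenyl]ethanone F4 to 1-[3-iodo-2-methoxy-4-(methoxymethoxy)phenyl]ethanone F5. Stille coupling with tributyl(3-methylbut-2-en-1-yl)stannane and Pd(PPh3)4 in DMF at 90 °C then gives 11, where the route is rejoined (9 and 10 are bypassed).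

**Further compounds**
F1 | step 8 | 3-[2-methoxy-4-(methoxymethoxy)-3-(3-methylbut-2-en-1-yl)phenyl]-5,7-bis(methoxymethoxy)-6-(3-methylbut-2-en-1-yl)chromane-3,4-diol (racemic) | OC1c2c(OCOC)c(CC=C(C)C)c(OCOC)cc2OCC1(O)c1ccc(OCOC)c(CC=C(C)C)c1OC
F2 | step 9 | 3-[2-methoxy-4-(methoxymethoxy)-3-(3-methylbut-2-en-1-yl)phenyl]-5,7-bis(methoxymethoxy)-6-(3-methylbut-2-en-1-yl)-4H-chromen-4-one | COCOc1ccc(-c2coc3cc(OCOC)c(CC=C(C)C)c(OCOC)c3c2=O)c(OC)c1CC=C(C)C
F3 | step 4 | 1-(2,4-dihydroxy-3-iodophenyl)ethanone | CC(=O)c1ccc(O)c(I)c1O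
F4 | step 4 | 1-[2-hydroxy-3-iodo-4-(methoxymethoxy)phenyl]ethanone | CC(=O)c1ccc(OCOC)c(I)c1O
F5 | step 4 | 1-[3-iodo-2-methoxy-4-(methoxymethoxy)phenyl]ethanone | CC(=O)c1ccc(OCOC)c(I)c1OC
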